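Everything rests on closing ring D, the 2,2-dimethylpyran fused to ring B at C2'–C3', late and in one flask. The precursor is an (R)-isoflavan whose ring B carries fluorine at C2', a formyl group at C3' and a MOM ether on O-4'. A Z-selective Wittig reaction of that aldehyde with a β-silyloxy ylide builds the C3''=C4'' alkene; desilylation then lets the tertiary alkoxide displace the C2' fluoride, forming the O1''–C2' aryl ether. The step exploits the position of C3' between C2' and the oxygenated C4': fluorine and OMOM steer formylation to C3', and fluorine decides which oxygen closes the pyran. The isoflavan comes from a coumarin by asymmetric hydrogenation.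

Key step: step 11

Remark on numbering: isoflavan numbering is used (ring A C5–C8, ring C O1–C4, ring B C1'–C6'); ring D is O1''–C2''(Me2)–C3''=C4''.
Assumption on stereochemistry: the (S)-configured ligand in step 7 is expected to give 3R by analogy with (E)-α-methylstilbene; if the first run shows the opposite sense, the (R)-ligand is used.
Assumption on supply: compounds 1, 3 and 14 are catalogue materials.

Step 1
Reactants: 1 2,4-dihydroxy-6-methoxybenzaldehyde
Product: 2 2-hydroxy-6-methoxy-4-(methoxymethoxy)benzaldehyde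
Conditions: MOMCl (1.05 equiv), iPr2NEt, CH2Cl2, 0 °C
Reagents that add atoms: chloromethyl methyl ether, COCCl
Why: The 4-OH is the more acidic phenol and is not held in the hydrogen bond to the aldehyde, so base-mediated MOM ether formation (Williamson-type O-alkylation) should occur there and leave the chelated 2-OH free.

Step 2
Reactants: 3 2-(2-fluoro-4-hydroxyphenyl)acetic acid
Product: 5 2-[2-fluoro-4-(methoxymethoxy)phenyl]acetic acid, via bis-MOM ester 4 (not isolated)
Conditions: MOMCl (2.5 equiv), iPr2NEt, CH2Cl2, 0 °C to rt; then LiOH, THF–H2O, rt; then 1 M HCl to pH 4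
Reagents that add atoms: chloromethyl methyl ether, COCCl; lithium hydroxide, [Li+].[OH-]
Why: Exhaustive methoxymethylation followed by saponification should remove only the acyl acetal ester, because the aryl MOM ether is stable to hydroxide (ester hydrolysis).

Step 3
Reactants: 2 2-hydroxy-6-methoxy-4-(methoxymethoxy)benzaldehyde; 5 2-[2-fluoro-4-(methoxymethoxy)phenyl]acetic acid
Product: 6 3-[2-fluoro-4-(methoxymethoxy)phenyl]-5-methoxy-7-(methoxymethoxy)-2H-chromen-2-one
Conditions: Ac2O, Et3N, 110 °C
Reagents that add atoms: none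
Why: In this Perkin–Oglialoro condensation the mixed anhydride of 5 acylates the phenol and the aryl acetate enolate condenses with the neighbouring aldehyde, so the lactone closes with the C3=C4 bond cis by necessity.

Step 4
Reactants: 6 3-[2-fluoro-4-(methoxymethoxy)phenyl]-5-methoxy-7-(methoxymethoxy)-2H-chromen-2-one
Product: 7 (Z)-2-[2-fluoro-4-(methoxymethoxy)phenyl]-3-[2-hydroxy-6-methoxy-4-(methoxymethoxy)phenyl]prop-2-en-1-ol
Conditions: iBu2AlH (5 equiv), CH2Cl2, −78 to 0 °C; aq. KNaC4H4O6 work-up (kept neutral)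
Reagents that add atoms: none
Why: iBu2AlH should reduce the lactone through the lactol to the allylic alcohol by 1,2-addition (lactone reduction), which keeps the Z geometry fixed by the coumarin ring and frees the phenol.

Step 5
Reactants: 7 (Z)-2-[2-fluoro-4-(methoxymethoxy)phenyl]-3-[2-hydroxy-6-methoxy-4-(methoxymethoxy)phenyl]prop-2-en-1-ol
Product: 8 3-[(Z)-2-[2-fluoro-4-(methoxymethoxy)phenyl]-3-hydroxyprop-1-en-1-yl]-2-hydroxy-4-methoxy-6-(methoxymethoxy)benzaldehyde
Conditions: MgCl2, Et3N, (CH2O)n, MeCN, 80 °C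
Reagents that add atoms: paraformaldehyde (as formaldehyde), C=O
Why: The magnesium-phenoxide-directed ortho-formylation (Casnati–Skattebøl) delivers formaldehyde only ortho to the free phenol, and the single open ortho position is the future C8, since O-7 is blocked as its MOM ether.

Step 6
Reactants: 8 3-[(Z)-2-[2-fluoro-4-(methoxymethoxy)phenyl]-3-hydroxyprop-1-en-1-yl]-2-hydroxy-4-methoxy-6-(methoxymethoxy)benzaldehyde
Product: 9 3-[2-fluoro-4-(methoxymethoxy)phenyl]-5-methoxy-7-(methoxymethoxy)-2H-chromene-8-carbaldehyde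
Conditions: PPh3, DIAD, THF, 0 °C to rt
Reagents that add atoms: none
Why: In this Mitsunobu etherification the acidic salicylaldehyde phenol should displace the activated primary allylic alcohol in a 6-exo-tet closure that forms ring C as the 2H-chromene.

Step 7
Reactants: 9 3-[2-fluoro-4-(methoxymethoxy)phenyl]-5-methoxy-7-(methoxymethoxy)-2H-chromene-8-carbaldehyde
Product: 10 (3R)-3-[2-fluoro-4-(methoxymethoxy)phenyl]-5-methoxy-7-(methoxymethoxy)-3,4-dihydro-2H-chromene-8-carbaldehyde
Conditions: H2 (50 bar), [Ir(cod)((S)-tBu-PHOX)]B[3,5-(CF3)2C6H3]4 (2 mol %), CH2Cl2, rt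
Reagents that add atoms: none
Why: Iridium–phosphinooxazoline asymmetric hydrogenation of the trisubstituted, aryl-conjugated alkene of a 3-aryl-2H-chromene should set C3 under catalyst control (the ligand pocket selects the alkene face), while MOM ethers, aryl fluoride and aldehyde are not reduced.

Step 8
Reactants: 10 (3R)-3-[2-fluoro-4-(methoxymethoxy)phenyl]-5-methoxy-7-(methoxymethoxy)-3,4-dihydro-2H-chromene-8-carbaldehyde
Product: 11 (3R)-8-(dimethoxymethyl)-3-[2-fluoro-4-(methoxymethoxy)phenyl]-5-methoxy-7-(methoxymethoxy)-3,4-dihydro-2H-chromene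
Conditions: HC(OMe)3, MeOH, PPTS (cat.), rt; Et3N quench
Reagents that add atoms: trimethyl orthoformate, COC(OC)OC; methanol, CO
Why: Acid-catalysed acetalisation driven by the orthoformate should mask the ring A aldehyde against the amide base and the ylide of the following steps.

Step 9
Reactants: 11 (3R)-8-(dimethoxymethyl)-3-[2-fluoro-4-(methoxymethoxy)phenyl]-5-methoxy-7-(methoxymethoxy)-3,4-dihydro-2H-chromene
Product: 13 3-[(3R)-8-(dimethoxymethyl)-5-methoxy-7-(methoxymethoxy)-3,4-dihydro-2H-chromen-3-yl]-2-fluoro-6-(methoxymethoxy)benzaldehyde, via C3' aryllithium 12 (not isolated)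
Conditions: LiN(iPr)2, THF, −78 °C; then DMF, −78 to 0 °C; aq. NH4Cl
Reagents that add atoms: N,N-dimethylformamide, CN(C)C=O
Why: In this directed ortho-metalation C3' lies between fluorine and the MOM ether and is the most acidic arene C–H, so the amide base should lithiate there (C6 of ring A would need an alkyllithium) and DMF formylates the aryllithium.

Step 10
Reactants: 14 methyltriphenylphosphonium bromide
Product: 17 [2-methyl-2-(trimethylsilyloxy)propyl]triphenylphosphonium bromide, via methylene ylide 15 (not isolated), via lithium betaine 16 (not isolated)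
Conditions: n-BuLi, THF, −78 to 0 °C; acetone, −78 °C; Me3SiCl, −78 °C to rt; precipitation from Et2O
Reagents that add atoms: acetone, CC(C)=O; chlorotrimethylsilane, C[Si](C)(C)Cl
Why: Wittig addition of the methylene ylide to acetone stops at the lithium betaine at −78 °C, and O-silylation of its alkoxide should give the β-silyloxyalkylphosphonium salt (betaine trapping).

Step 11
Reactants: 13 3-[(3R)-8-(dimethoxymethyl)-5-methoxy-7-(methoxymethoxy)-3,4-dihydro-2H-chromen-3-yl]-2-fluoro-6-(methoxymethoxy)benzaldehyde; 17 [2-methyl-2-(trimethylsilyloxy)propyl]triphenylphosphonium bromide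
Product: 20 (3R)-8-(dimethoxymethyl)-5-methoxy-7-(methoxymethoxy)-3-[5-(methoxymethoxy)-2,2-dimethyl-2H-chromen-8-yl]-3,4-dihydro-2H-chromene, via silyloxy ylide 18 (not isolated), via Z-alkenyl silyl ether 19 (not isolated)
Conditions: 17, KN(SiMe3)2, THF, −78 °C; then 13, −78 °C to rt; then KOtBu, DMSO, 60 °C
Reagents that add atoms: none
Why: KN(SiMe3)2 turns 17 into the non-stabilised ylide 18, which adds to the only free aldehyde (at C3' of ring B) under lithium-free kinetic control through the cis-oxaphosphetane and should give the (Z)-alkene 19 with loss of Ph3PO; KOtBu in DMSO then cleaves the O–Si bond and the tertiary potassium alkoxide attacks C2' and expels fluoride through a Meisenheimer-type σ-adduct (addition–elimination). The closest known reactions are the Z-selective Wittig olefination of ortho-substituted benzaldehydes with β-silyloxyalkyl ylides and the intramolecular SNAr etherification of 2-fluoroaryl alkoxides used for chromans, here run in one flask. Ring D closes in a 6-exo sense, O1'' attacking the arene carbon C2' from a side chain held cis by the Z-alkene, while the C3''=C4'' bond is made beforehand in the intermolecular olefination. No stereocentre is created; the element that matters is the alkene geometry, which the potassium base at −78 °C and the two ortho substituents of the aldehyde should secure, and any E-isomer cannot cyclise and is separated. The step needs chemoselectivity between the two formyl carbons, which the dimethyl acetal on ring A secures, and regioselectivity between O-2' and O-4', which is fixed because only C2' carries a leaving group and O-4' is a MOM ether. C3 is not at risk because its C–H bond is not acidified.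

Step 12
Reactants: 20 (3R)-8-(dimethoxymethyl)-5-methoxy-7-(methoxymethoxy)-3-[5-(methoxymethoxy)-2,2-dimethyl-2H-chromen-8-yl]-3,4-dihydro-2H-chromene
Product: 21 (3R)-7-hydroxy-3-(5-hydroxy-2,2-dimethyl-2H-chromen-8-yl)-5-methoxy-3,4-dihydro-2H-chromene-8-carbaldehyde
Conditions: 2 M aq. HCl, THF–MeOH, 40 °C
Reagents that add atoms: water, O
Why: Aqueous acid should hydrolyse the dimethyl acetal and the two aryl MOM acetals (acetal hydrolysis), while the methyl ether on O-5 and the 2,2-dimethylchromene are expected to survive these mild conditions.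

Compound list
1 | 2,4-dihydroxy-6-methoxybenzaldehyde | COc1cc(O)cc(O)c1C=O | starting material
2 | 2-hydroxy-6-methoxy-4-(methoxymethoxy)benzaldehyde | COCOc1cc(O)c(C=O)c(OC)c1 | intermediate
3 | 2-(2-fluoro-4-hydroxyphenyl)acetic acid | OC(=O)Cc1ccc(O)cc1F | starting material
4 | methoxymethyl 2-[2-fluoro-4-(methoxymethoxy)phenyl]acetate (bis-MOM ester) | COCOC(=O)Cc1ccc(OCOC)cc1F | intermediate
5 | 2-[2-fluoro-4-(methoxymethoxy)phenyl]acetic acid | COCOc1ccc(CC(=O)O)c(F)c1 | intermediate
6 | 3-[2-fluoro-4-(methoxymethoxy)phenyl]-5-methoxy-7-(methoxymethoxy)-2H-chromen-2-one | COCOc1ccc(C2=Cc3c(OC)cc(OCOC)cc3OC2=O)c(F)c1 | intermediate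
7 | (Z)-2-[2-fluoro-4-(methoxymethoxy)phenyl]-3-[2-hydroxy-6-methoxy-4-(methoxymethoxy)phenyl]prop-2-en-1-ol | OC/C(c1ccc(OCOC)cc1F)=C\c1c(O)cc(OCOC)cc1OC | intermediate
8 | 3-[(Z)-2-[2-fluoro-4-(methoxymethoxy)phenyl]-3-hydroxyprop-1-en-1-yl]-2-hydroxy-4-methoxy-6-(methoxymethoxy)benzaldehyde | OC/C(c1ccc(OCOC)cc1F)=C\c1c(O)c(C=O)c(OCOC)cc1OC | intermediate
9 | 3-[2-fluoro-4-(methoxymethoxy)phenyl]-5-methoxy-7-(methoxymethoxy)-2H-chromene-8-carbaldehyde | COc1cc(OCOC)c(C=O)c2c1C=C(c1ccc(OCOC)cc1F)CO2 | intermediate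
10 | (3R)-3-[2-fluoro-4-(methoxymethoxy)phenyl]-5-methoxy-7-(methoxymethoxy)-3,4-dihydro-2H-chromene-8-carbaldehyde | COc1cc(OCOC)c(C=O)c2c1C[C@H](c1ccc(OCOC)cc1F)CO2 | intermediate
11 | (3R)-8-(dimethoxymethyl)-3-[2-fluoro-4-(methoxymethoxy)phenyl]-5-methoxy-7-(methoxymethoxy)-3,4-dihydro-2H-chromene | COc1cc(OCOC)c(C(OC)OC)c2c1C[C@H](c1ccc(OCOC)cc1F)CO2 | intermediate
12 | C3' aryllithium of 11 | COc1cc(OCOC)c(C(OC)OC)c2c1C[C@H](c1ccc(OCOC)c([Li])c1F)CO2 | intermediate
13 | 3-[(3R)-8-(dimethoxymethyl)-5-methoxy-7-(methoxymethoxy)-3,4-dihydro-2H-chromen-3-yl]-2-fluoro-6-(methoxymethoxy)benzaldehyde | COc1cc(OCOC)c(C(OC)OC)c2c1C[C@H](c1ccc(OCOC)c(C=O)c1F)CO2 | intermediate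
14 | methyltriphenylphosphonium bromide | C[P+](c1ccccc1)(c1ccccc1)c1ccccc1.[Br-] | starting material
15 | methylidene(triphenyl)phosphorane (methylene ylide) | C=P(c1ccccc1)(c1ccccc1)c1ccccc1 | intermediate
16 | 2-methyl-1-(triphenylphosphonio)propan-2-olate, LiBr adduct (lithium betaine) | [Li+].[O-]C(C)(C)C[P+](c1ccccc1)(c1ccccc1)c1ccccc1.[Br-] | intermediate
17 | [2-methyl-2-(trimethylsilyloxy)propyl]triphenylphosphonium bromide | C[Si](C)(C)OC(C)(C)C[P+](c1ccccc1)(c1ccccc1)c1ccccc1.[Br-] | intermediate
18 | [2-methyl-2-(trimethylsilyloxy)propylidene]triphenylphosphorane (silyloxy ylide) | C[Si](C)(C)OC(C)(C)C=P(c1ccccc1)(c1ccccc1)c1ccccc1 | intermediate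
19 | (3R)-8-(dimethoxymethyl)-3-{2-fluoro-4-(methoxymethoxy)-3-[(Z)-3-methyl-3-(trimethylsilyloxy)but-1-en-1-yl]phenyl}-5-methoxy-7-(methoxymethoxy)-3,4-dihydro-2H-chromene (Z-alkenyl silyl ether) | COc1cc(OCOC)c(C(OC)OC)c2c1C[C@H](c1ccc(OCOC)c(/C=C\C(C)(C)O[Si](C)(C)C)c1F)CO2 | intermediate
20 | (3R)-8-(dimethoxymethyl)-5-methoxy-7-(methoxymethoxy)-3-[5-(methoxymethoxy)-2,2-dimethyl-2H-chromen-8-yl]-3,4-dihydro-2H-chromene | COc1cc(OCOC)c(C(OC)OC)c2c1C[C@H](c1ccc(OCOC)c3c1OC(C)(C)C=C3)CO2 | intermediate
21 | (3R)-7-hydroxy-3-(5-hydroxy-2,2-dimethyl-2H-chromen-8-yl)-5-methoxy-3,4-dihydro-2H-chromene-8-carbaldehyde | COc1cc(O)c(C=O)c2c1C[C@H](c1ccc(O)c3c1OC(C)(C)C=C3)CO2 | target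

Total step count: 12.
Longest linear sequence: 10 steps (steps 1, 3, 4, 5, 6, 7, 8, 9, 11, 12; steps 2 and 10 supply the two side branches).

Steps most likely to fail

Step 11. The ylide may lose silanolate by β-elimination before it adds, the olefination may give too much E-alkene (which cannot cyclise), or fluoride displacement on the electron-rich, doubly ortho-substituted arene may be slow. The fallback sets out from 13 and makes the two bonds one after the other. Stork–Zhao olefination of 13 with the ylide from (iodomethyl)triphenylphosphonium iodide and NaN(SiMe3)2 (THF–DMPU, −78 °C) should give the (Z)-vinyl iodide, (3R)-8-(dimethoxymethyl)-3-{2-fluoro-3-[(Z)-2-iodoethenyl]-4-(methoxymethoxy)phenyl}-5-methoxy-7-(methoxymethoxy)-3,4-dihydro-2H-chromene F1. Iodine–lithium exchange with t-BuLi at −78 °C proceeds with retention of geometry, and addition to acetone should give the (Z)-tertiary allylic alcohol, (Z)-4-{3-[(3R)-8-(dimethoxymethyl)-5-methoxy-7-(methoxymethoxy)-3,4-dihydro-2H-chromen-3-yl]-2-fluoro-6-(methoxymethoxy)phenyl}-2-methylbut-3-en-2-ol F2. KOtBu in DMSO at 60 °C then closes ring D by intramolecular SNAr, and the route is rejoined at 20.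

Step 7. Facial selectivity may be poor because the ortho-fluorine twists ring B out of the alkene plane, and the aldehyde or acid generated from the catalyst may slow or divert the hydrogenation. The fallback sets out from 7 and moves the asymmetric step to the acyclic allylic alcohol, before the aldehyde exists. Hydroxyl-directed hydrogenation of 7 with Ru(OAc)2(BINAP) under H2 in MeOH (ligand antipode chosen to give 2R) should give the saturated diol, (2R)-2-[2-fluoro-4-(methoxymethoxy)phenyl]-3-[2-hydroxy-6-methoxy-4-(methoxymethoxy)phenyl]propan-1-ol F3. Ortho-formylation with MgCl2, Et3N and paraformaldehyde should give 3-[(2R)-2-[2-fluoro-4-(methoxymethoxy)phenyl]-3-hydroxypropyl]-2-hydroxy-4-methoxy-6-(methoxymethoxy)benzaldehyde F4. Mitsunobu closure of ring C (PPh3, DIAD) rejoins the route at 10.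

Step 12. While the MOM ethers are being cleaved, protic acid may add solvent across the electron-rich C3''=C4'' bond or open ring D. The fallback sets out from 20 and separates the two deprotections. Buffered hydrolysis of the acetal alone (PPTS, acetone–water, rt) should give the bis-MOM aldehyde, (3R)-5-methoxy-7-(methoxymethoxy)-3-[5-(methoxymethoxy)-2,2-dimethyl-2H-chromen-8-yl]-3,4-dihydro-2H-chromene-8-carbaldehyde F5. The two aryl MOM ethers are then removed without protic acid by Me3SiOTf and 2,2'-bipyridyl in CH2Cl2 at 0 °C followed by water, which should give 21.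

Further compounds
F1 | step 11 | (3R)-8-(dimethoxymethyl)-3-{2-fluoro-3-[(Z)-2-iodoethenyl]-4-(methoxymethoxy)phenyl}-5-methoxy-7-(methoxymethoxy)-3,4-dihydro-2H-chromene | COc1cc(OCOC)c(C(OC)OC)c2c1C[C@H](c1ccc(OCOC)c(/C=C\I)c1F)CO2
F2 | step 11 | (Z)-4-{3-[(3R)-8-(dimethoxymethyl)-5-methoxy-7-(methoxymethoxy)-3,4-dihydro-2H-chromen-3-yl]-2-fluoro-6-(methoxymethoxy)phenyl}-2-methylbut-3-en-2-ol | COc1cc(OCOC)c(C(OC)OC)c2c1C[C@H](c1ccc(OCOC)c(/C=C\C(C)(C)O)c1F)CO2
F3 | step 7 | (2R)-2-[2-fluoro-4-(methoxymethoxy)phenyl]-3-[2-hydroxy-6-methoxy-4-(methoxymethoxy)phenyl]propan-1-ol | COc1cc(OCOC)cc(O)c1C[C@H](c1ccc(OCOC)cc1F)CO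
F4 | step 7 | 3-[(2R)-2-[2-fluoro-4-(methoxymethoxy)phenyl]-3-hydroxypropyl]-2-hydroxy-4-methoxy-6-(methoxymethoxy)benzaldehyde | COc1cc(OCOC)c(C=O)c(O)c1C[C@H](c1ccc(OCOC)cc1F)CO
F5 | step 12 | (3R)-5-methoxy-7-(methoxymethoxy)-3-[5-(methoxymethoxy)-2,2-dimethyl-2H-chromen-8-yl]-3,4-dihydro-2H-chromene-8-carbaldehyde | COc1cc(OCOC)c(C=O)c2c1C[C@H](c1ccc(OCOC)c3c1OC(C)(C)C=C3)CO2
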